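## The problem

4-O-Demethylplanaic acid (11) is a depside: two 2-methoxy-6-pentylbenzoyl units oxygenated at C4, joined by an ester between the C1 carbonyl of ring A (the acyl ring, free phenol at C4) and O4 of ring B (the acid ring, free carboxyl at C1). The molecule has no stereocentre, so the difficulties are regiochemistry on two 1,2,3,5-tetrasubstituted benzene rings, chemoselectivity and protecting-group order. The ester carbonyl sits between a methoxy and a pentyl group, and a di-ortho-substituted benzoic acid of this kind is a poor acyl donor that normally needs forcing activation. Once made, the link is an aryl ester whose leaving group, the ring B phenoxide, is stabilised by a para carboxyl function, so hydroxide, alkoxides and unbuffered fluoride endanger it; the electron-rich ring B acid is also prone to decarboxylation in hot acid. One phenol and two aryl methyl ethers rule out a late selective demethylation, so the methyl ethers must be carried from the start, and the ring A phenol and ring B carboxyl need masks that come off under near-neutral conditions. Both rings have the skeleton of 3-methoxy-5-pentylphenol (2) plus one carbon on the ring position between methoxy and pentyl, so one aryl building block can feed both halves. The enabling feature is that the ester carbonyl is a single carbon bonded only to C1 of ring A and to the phenolic O4 of ring B, the pattern created when an aryl halide, carbon monoxide (5) and a phenol meet on palladium.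

## Retrosynthesis

**11 back to 9.** The benzyl–oxygen bond of a ring B benzyl ester and the silicon–oxygen bond of a ring A triisopropylsilyl ether are cut, leading from 11 through phenol ester 10 to the fully protected depside 9. A benzyl ester is preferred to a simple alkyl ester because hydrogenolysis is neutral and leaves the aryl ester alone, whereas saponification would open the depside link first. The silyl ether keeps the ring A oxygen from acting as a nucleophile in the coupling, steers the iodination further back, and can be removed beside a benzyl ester. Desilylation is placed before hydrogenolysis so that 11 is obtained by filtration alone. The forward reactions must be a buffered fluoride cleavage that spares two esters and a clean hydrogenolysis.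

**9 back to 4, 5 and 8.** Both bonds to the ester carbonyl carbon are cut, C1(ring A)–C(=O) and C(=O)–O4(ring B), giving aryl iodide 4, carbon monoxide 5 and phenol 8. Cutting only the carbonyl–oxygen bond would need the 2,6-disubstituted acid and its activation. Cutting only the aryl–carbonyl bond would need an aryl organometallic too basic for the benzyl ester of ring B. The three-component cut generates the acyl donor as an aroylpalladium species under a weak amine base. A C42 depside falls into a C21 iodide and a C20 phenol of common origin. The forward reaction must insert 5 faster than the aryl–palladium bond is reduced and must see only one competent nucleophile, hence the silyl mask on 4 and the need for 8 to be free of benzyl alcohol 6.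

**8 back to 4, 5 and 6.** The silicon–oxygen bond of 7 is cut, and then the two bonds to its ester carbonyl, which returns to the same iodide 4 with 6 as nucleophile. Against metalation, carboxylation and benzylation this is one step with no organometallic, and ring B needs no building block of its own. The step also rehearses oxidative addition and insertion of 5 at the hindered carbon with a more forgiving nucleophile. The forward reaction must tolerate the aryl silyl ether at 90 °C.

**4 back to 1.** The C–I bond of 4 is cut to give silyl ether 3, then the O–Si bond to give phenol 2, then one O–CH3 bond to give olivetol 1. Three ring positions of 3 are open. C2 lies between the two oxygens, C6 lies between the silyloxy group and the pentyl chain, and C4 lies between methoxy and pentyl, para to the silyloxy group. The bulky silyl group shields C2 and C6, and C4 is activated by both oxygens. Iodinating 2 before silylation would rely on the hydroxyl alone and risks ortho products, so the silyl group is introduced first. Compound 1 is symmetric, commercial and already carries the pentyl chain and the 1,3,5-pattern, so its monomethylation raises only a statistical question.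

## Roads not taken

**Alternative 1:** Ring B would be built from acyclic material by a Danheiser-type benzannulation. The cut removes the C1–C2, C3–C4 and C4–C5 bonds of ring B and leads to benzyl 2-diazo-4-methylidene-3-oxononanoate A1 and methoxyacetylene A3.
- Forward key step: photochemical Wolff rearrangement of A1 gives the ester-substituted vinylketene A2. [2+2] addition of A3, four-electron ring opening of the cyclobutenone, six-electron electrocyclisation and tautomerisation should give benzyl 4-hydroxy-2-methoxy-6-pentylbenzoate A4, the same compound as 8.
- Merit: every substituent of ring B is placed by the connectivity of the annulation. In this respect it is better than the chosen plan, whose step 3 depends on steric steering.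
- Weak points: A2 is also an acylketene and can react with the electron-rich alkyne as an oxadiene, giving a pyranone instead of the cyclobutenone. A3 is volatile and unstable and must be made and used cold. A1 needs several steps of its own. The sequence delivers only one ring, so ring A and the hindered ester bond remain unsolved.
- Comparison: the chosen plan buys ring, chain and oxygen pattern with 1, draws both rings from iodide 4 and forms the depside link in its key step. It gives up the regiochemical certainty of the annulation.

**Alternative 2:** The ring A acid would be assembled on an aryne. The cut removes the C6–pentyl and C1–carboxyl bonds and leads to (3-fluoro-5-methoxyphenoxy)triisopropylsilane A5 and pentyllithium A6.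
- Forward key step: A6 deprotonates A5 between fluorine and methoxy, fluoride is lost, a second equivalent of A6 adds to the aryne at the carbon remote from methoxy, and carboxylation of the aryllithium gives 2-methoxy-6-pentyl-4-(triisopropylsilyloxy)benzoic acid A7.
- Merits: two carbon–carbon bonds form in one flask, with regiochemistry from the known preference of 3-alkoxyarynes for attack meta to oxygen. Benzylation and desilylation of A7 would give 8, so one intermediate again serves both rings. The overall sequence would be about one step shorter than the chosen route, and its mixed-anhydride esterification is a proven way to depsides.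
- Weak points: three selective events must follow each other at low temperature. Lithiation must occur only at the site between fluorine and methoxy, the product aryllithium must not add to more aryne or deprotonate A5, and A6 has to be prepared. The route ends at the hindered acid, so the depside bond still requires strong activation of a 2,6-disubstituted acid.
- Comparison: the chosen plan avoids a stoichiometric organolithium cascade and generates the acyl donor catalytically under a weak base, at the cost of one more step. A7 is kept in reserve as F1 in the fallback to step 6.

**Alternative 3:** Ring A would be closed last, on the intact ester. The cut removes the C1–C6 bond of ring A and leads to benzyl 2-methoxy-6-pentyl-4-[(3,5,7-trioxododecanoyl)oxy]benzoate A8, the ester of 8 with an open tetraketide chain.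
- Forward key step: mild base makes C2 of the chain add to the C7 ketone, and acid dehydrates and aromatises to benzyl 4-[(2,4-dihydroxy-6-pentylbenzoyl)oxy]-2-methoxy-6-pentylbenzoate A9.
- Merit: the ester bond is made while its acyl carbon is an unhindered aliphatic carbonyl, so the steric problem disappears. This solves the hindered-ester problem as well as the chosen plan does, and more elegantly.
- Weak points: the chain can also cyclise by C-acylation of C6 onto C1 or by lactonisation of the C5 enol oxygen onto C1. Both expel the ring B phenoxide and destroy the depside. A9 carries two free ring A hydroxyls, and the one to be methylated is the chelated, less reactive 2-hydroxyl. Protection of the 4-hydroxyl, methylation under base beside a labile aryl ester and deprotection would add three steps at a sensitive stage.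
- Comparison: the chosen plan fixes the methyl ether pattern in 2 from the first step and has no ambiguity of cyclisation mode.

Key step: step 6

## Route

Step 1
Reactants: 1 olivetol (5-pentylbenzene-1,3-diol)
Product: 2 3-methoxy-5-pentylphenol
Conditions: MeI (1.0 equiv), K2CO3 (1.0 equiv), acetone, reflux
Reagents that add atoms: iodomethane, CI
Why: Williamson O-methylation of a symmetric resorcinol; with one equivalent of MeI the mono-ether should be the main component of a statistical mixture, separable on silica from diol and di-ether, with recovered 1 recycled.

Step 2
Reactants: 2 3-methoxy-5-pentylphenol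
Product: 3 (3-methoxy-5-pentylphenoxy)triisopropylsilane
Conditions: TIPSCl, imidazole, DMF, rt
Reagents that add atoms: triisopropylsilyl chloride, CC(C)[Si](Cl)(C(C)C)C(C)C
Why: Imidazole-promoted silylation of an unhindered phenol; the phenol oxygen is flanked only by ring hydrogens, so even the bulky silyl chloride should react cleanly.

Step 3
Reactants: 3 (3-methoxy-5-pentylphenoxy)triisopropylsilane
Product: 4 (4-iodo-3-methoxy-5-pentylphenoxy)triisopropylsilane
Conditions: NIS, CF3CO2H (10 mol %), MeCN, 0 °C to rt
Reagents that add atoms: N-iodosuccinimide, O=C1CCC(=O)N1I
Why: Electrophilic aromatic iodination with acid-activated NIS; C4 is ortho to methoxy and para to silyloxy, while the other doubly activated positions (C2 and C6) lie next to the triisopropylsilyloxy group and are shielded by it, and the first iodine deactivates the ring against a second.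

Step 4
Reactants: 4 (4-iodo-3-methoxy-5-pentylphenoxy)triisopropylsilane; 5 carbon monoxide; 6 benzyl alcohol (3 equiv)
Product: 7 benzyl 2-methoxy-6-pentyl-4-(triisopropylsilyloxy)benzoate
Conditions: Pd(OAc)2 (5 mol %), Xantphos (7.5 mol %), Et3N (3 equiv), CO (5 bar), toluene, 90 °C
Reagents that add atoms: none
Why: Palladium-catalysed alkoxycarbonylation of an aryl iodide (Heck carbonylation): oxidative addition, insertion of 5, and alcoholysis of the aroylpalladium complex by 6 with Et3N taking up HI; the aryl silyl ether and methyl ether are inert, and excess 6 is removed on silica.

Step 5
Reactants: 7 benzyl 2-methoxy-6-pentyl-4-(triisopropylsilyloxy)benzoate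
Product: 8 benzyl 4-hydroxy-2-methoxy-6-pentylbenzoate
Conditions: Bu4NF, AcOH, THF, 0 °C
Reagents that add atoms: none
Why: Fluoride cleavage of an aryl silyl ether driven by the strong Si–F bond; acetic acid keeps the phenol protonated, and the di-ortho-substituted benzyl ester should not be touched.

Step 6
Reactants: 4 (4-iodo-3-methoxy-5-pentylphenoxy)triisopropylsilane; 5 carbon monoxide; 8 benzyl 4-hydroxy-2-methoxy-6-pentylbenzoate (1.2 equiv)
Product: 9 benzyl 2-methoxy-4-{[2-methoxy-6-pentyl-4-(triisopropylsilyloxy)benzoyl]oxy}-6-pentylbenzoate
Conditions: Pd(OAc)2 (5 mol %), Xantphos (7.5 mol %), Et3N (3 equiv), CO (5 bar), toluene, 100 °C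
Reagents that add atoms: none
Why: Pd(OAc)2 is reduced in the flask to zerovalent palladium carrying Xantphos, which inserts into the C–I bond of 4; 5 then inserts into the aryl–palladium bond to give an aroyl complex of divalent palladium, which relieves the crowding between the metal and the two ortho substituents. The triethylammonium phenoxide of 8, whose phenol is acidified by the para ester, replaces iodide on palladium, and C–O reductive elimination releases aryl ester 9 and returns zerovalent palladium while Et3N takes up HI. The closest known reaction type is the palladium-catalysed aryloxycarbonylation of aryl iodides with carbon monoxide and phenols; di-ortho-substituted iodides lie at the demanding end of its scope, and step 4 tests oxidative addition and insertion on the same iodide beforehand. No ring is closed and no stereocentre is formed. The selectivity needed is chemoselectivity: insertion of 5 must outrun direct aryl–oxygen coupling and reduction of the aryl–palladium bond, which the pressure of 5, the reluctance of a hindered electron-rich arylpalladium to eliminate a diaryl ether and the wide bite angle of Xantphos should secure. Only one nucleophile is present, because the oxygen of 4 is silylated and 8 is used free of 6; exchange of 8 at the new ester would be degenerate, and the hindered benzyl ester is not attacked.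

Step 7
Reactants: 9 benzyl 2-methoxy-4-{[2-methoxy-6-pentyl-4-(triisopropylsilyloxy)benzoyl]oxy}-6-pentylbenzoate
Product: 10 benzyl 4-[(4-hydroxy-2-methoxy-6-pentylbenzoyl)oxy]-2-methoxy-6-pentylbenzoate
Conditions: Bu4NF, AcOH, THF, 0 °C
Reagents that add atoms: none
Why: Buffered fluoride desilylation of an aryl silyl ether as in step 5; with acetic acid present no free phenoxide or naked fluoride persists, and the depside carbonyl is shielded by its methoxy and pentyl neighbours.

Step 8
Reactants: 10 benzyl 4-[(4-hydroxy-2-methoxy-6-pentylbenzoyl)oxy]-2-methoxy-6-pentylbenzoate
Product: 11 4-[(4-hydroxy-2-methoxy-6-pentylbenzoyl)oxy]-2-methoxy-6-pentylbenzoic acid (4-O-demethylplanaic acid)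
Conditions: H2 (1 atm), Pd/C (10 wt % Pd), EtOAc, rt
Reagents that add atoms: none
Why: Hydrogenolysis of a benzyl ester over Pd/C is neutral and leaves aryl esters, aryl ethers and the phenol untouched; filtration and evaporation at room temperature avoid decarboxylation of the electron-rich acid.

## Compound list

1 | olivetol (5-pentylbenzene-1,3-diol) | CCCCCc1cc(O)cc(O)c1 | starting material
2 | 3-methoxy-5-pentylphenol | CCCCCc1cc(O)cc(OC)c1 | intermediate
3 | (3-methoxy-5-pentylphenoxy)triisopropylsilane | CCCCCc1cc(OC)cc(O[Si](C(C)C)(C(C)C)C(C)C)c1 | intermediate
4 | (4-iodo-3-methoxy-5-pentylphenoxy)triisopropylsilane | CCCCCc1cc(O[Si](C(C)C)(C(C)C)C(C)C)cc(OC)c1I | intermediate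
5 | carbon monoxide | [C-]#[O+] | starting material
6 | benzyl alcohol | OCc1ccccc1 | starting material
7 | benzyl 2-methoxy-6-pentyl-4-(triisopropylsilyloxy)benzoate | CCCCCc1cc(O[Si](C(C)C)(C(C)C)C(C)C)cc(OC)c1C(=O)OCc1ccccc1 | intermediate
8 | benzyl 4-hydroxy-2-methoxy-6-pentylbenzoate | CCCCCc1cc(O)cc(OC)c1C(=O)OCc1ccccc1 | intermediate
9 | benzyl 2-methoxy-4-{[2-methoxy-6-pentyl-4-(triisopropylsilyloxy)benzoyl]oxy}-6-pentylbenzoate | CCCCCc1cc(O[Si](C(C)C)(C(C)C)C(C)C)cc(OC)c1C(=O)Oc1cc(CCCCC)c(C(=O)OCc2ccccc2)c(OC)c1 | intermediate
10 | benzyl 4-[(4-hydroxy-2-methoxy-6-pentylbenzoyl)oxy]-2-methoxy-6-pentylbenzoate | CCCCCc1cc(O)cc(OC)c1C(=O)Oc1cc(CCCCC)c(C(=O)OCc2ccccc2)c(OC)c1 | intermediate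
11 | 4-[(4-hydroxy-2-methoxy-6-pentylbenzoyl)oxy]-2-methoxy-6-pentylbenzoic acid (4-O-demethylplanaic acid) | CCCCCc1cc(OC(=O)c2c(CCCCC)cc(O)cc2OC)cc(OC)c1C(=O)O | target

## Step count and least certain steps

Total step count: 8. Longest linear sequence: 8 steps (1 → 2 → 3 → 4 → 7 → 8 → 9 → 10 → 11), because iodide 4 enters both step 4 and step 6.

**Step 6 (key step).** The aroylpalladium intermediate, flanked by methoxy and pentyl, may be attacked too slowly by the weakly nucleophilic, ester-bearing phenoxide. Reduction of the aryl–palladium bond (loss of iodine without carbonylation) or deposition of palladium metal at 100 °C would then take over. The fallback sets out from 4 and makes the ester by classical acylation. Iodine–magnesium exchange with iPrMgCl·LiCl in THF (0 °C to rt) and carboxylation with CO2 should give 2-methoxy-6-pentyl-4-(triisopropylsilyloxy)benzoic acid F1. Trifluoroacetic anhydride in toluene converts it into 2-methoxy-6-pentyl-4-(triisopropylsilyloxy)benzoic trifluoroacetic anhydride F2. F2 ionises readily to an electron-rich acylium ion and should acylate 8 in the same flask. The fallback rejoins the route at 9.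

**Step 3.** Iodination may be poorly regioselective, with attack para to methoxy (at C6) despite the neighbouring silyl group, or the acid catalyst may cause partial loss of the silyl group. The fallback sets out from 2 and reverses the order of events. Iodination of the free phenol with NIS and catalytic TsOH in MeCN relies on the hydroxyl as the stronger para director and should give 4-iodo-3-methoxy-5-pentylphenol F3. Silylation with TIPSCl and imidazole then rejoins the route at 4.

**Step 1.** Methylation is statistical, so over-alkylation to the di-ether beside unreacted diol caps the throughput. The fallback sets out from 1 with exhaustive methylation (excess MeI, K2CO3) to 1,3-dimethoxy-5-pentylbenzene F4. Heating F4 with NaSEt in DMF at 140 °C removes one methyl group by SN2 attack of thiolate and stops there, because the phenoxide formed resists a second demethylation. Acidic work-up rejoins the route at 2.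

**Step 7.** Fluoride or the liberated ring A phenoxide may open the depside ester by acyl transfer, since the ring B phenoxide is a good leaving group, or may attack the benzyl ester. The fallback sets out from 4 and never exposes the depside to fluoride. Desilylation of 4 with Bu4NF and AcOH gives 4-iodo-3-methoxy-5-pentylphenol F3. Benzylation with benzyl bromide and K2CO3 in DMF gives 5-(benzyloxy)-2-iodo-1-methoxy-3-pentylbenzene F5. The carbonylative coupling of step 6, run with F5, 5 and 8, should give benzyl 4-{[4-(benzyloxy)-2-methoxy-6-pentylbenzoyl]oxy}-2-methoxy-6-pentylbenzoate F6. One hydrogenolysis over Pd/C removes both benzyl groups and rejoins the route at 11.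

## Further compounds

F1 | step 6 | 2-methoxy-6-pentyl-4-(triisopropylsilyloxy)benzoic acid | CCCCCc1cc(O[Si](C(C)C)(C(C)C)C(C)C)cc(OC)c1C(=O)O
F2 | step 6 | 2-methoxy-6-pentyl-4-(triisopropylsilyloxy)benzoic trifluoroacetic anhydride | CCCCCc1cc(O[Si](C(C)C)(C(C)C)C(C)C)cc(OC)c1C(=O)OC(=O)C(F)(F)F
F3 | step 3 | 4-iodo-3-methoxy-5-pentylphenol | CCCCCc1cc(O)cc(OC)c1I
F4 | step 1 | 1,3-dimethoxy-5-pentylbenzene | CCCCCc1cc(OC)cc(OC)c1
F5 | step 7 | 5-(benzyloxy)-2-iodo-1-methoxy-3-pentylbenzene | CCCCCc1cc(OCc2ccccc2)cc(OC)c1I
F6 | step 7 | benzyl 4-{[4-(benzyloxy)-2-methoxy-6-pentylbenzoyl]oxy}-2-methoxy-6-pentylbenzoate | CCCCCc1cc(OCc2ccccc2)cc(OC)c1C(=O)Oc1cc(CCCCC)c(C(=O)OCc2ccccc2)c(OC)c1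
A1 | alternative 1 | benzyl 2-diazo-4-methylidene-3-oxononanoate | CCCCCC(=C)C(=O)C(=[N+]=[N-])C(=O)OCc1ccccc1
A2 | alternative 1 | benzyl 3-methylidene-2-(oxomethylidene)octanoate | CCCCCC(=C)C(=C=O)C(=O)OCc1ccccc1
A3 | alternative 1 | methoxyacetylene | COC#C
A4 | alternative 1 | benzyl 4-hydroxy-2-methoxy-6-pentylbenzoate | CCCCCc1cc(O)cc(OC)c1C(=O)OCc1ccccc1
A5 | alternative 2 | (3-fluoro-5-methoxyphenoxy)triisopropylsilane | COc1cc(F)cc(O[Si](C(C)C)(C(C)C)C(C)C)c1
A6 | alternative 2 | pentyllithium | [Li]CCCCC
A7 | alternative 2 | 2-methoxy-6-pentyl-4-(triisopropylsilyloxy)benzoic acid | CCCCCc1cc(O[Si](C(C)C)(C(C)C)C(C)C)cc(OC)c1C(=O)O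
A8 | alternative 3 | benzyl 2-methoxy-6-pentyl-4-[(3,5,7-trioxododecanoyl)oxy]benzoate | CCCCCC(=O)CC(=O)CC(=O)CC(=O)Oc1cc(CCCCC)c(C(=O)OCc2ccccc2)c(OC)c1
A9 | alternative 3 | benzyl 4-[(2,4-dihydroxy-6-pentylbenzoyl)oxy]-2-methoxy-6-pentylbenzoate | CCCCCc1cc(O)cc(O)c1C(=O)Oc1cc(CCCCC)c(C(=O)OCc2ccccc2)c(OC)c1
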